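**Retrosynthetic overview**

- β-HIVS 15 ⇒ (R)-shikonin 13 + 3-hydroxy-3-methylbutanoic acid 14: the side-chain ester C–O bond is made last, because only the side-chain OH is free of a peri hydrogen bond.
- 13 ⇒ leuco-level tetraether 11, in which the peri oxygen pairs O1/O8 and O4/O5 are tied back as two di-tert-butylsilylene (1,3,2-dioxasiline) rings; fluoride and O2 open both rings and restore the quinone.
- 11 ⇒ aryl pinacol boronate 5 + homoprenyl carbamate 7: the C2–C1′ bond is made by an asymmetric lithiation–borylation (1,2-shift of C2 from boron to C1′), and the C–B bond left at C1′ is oxidised to C–O in the same flask.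
- Enabling feature: C1′ is an sp3 CH that carries one oxygen and sits directly on sp2 C2 of the naphthalene bicycle, so it can be delivered as an enantioenriched α-oxygenated carbenoid that accepts C2 from boron. In the tetra-O-protected leuco form C2, C3, C6 and C7 are symmetry-equivalent (2- and 6-substituted naphthazarins are tautomers of one compound), so the C2–B bond is placed without a regiochemical question.
- Ring order: the naphthalene bicycle is bought as naphthazarin 1 and reduced to its 2,3-dihydro (leuco) form 2; the two dioxasiline rings are closed in step 2 and removed in step 7; no carbocycle is built.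

Key step: step 6

**Route**

Step 1
Reactants: 1 naphthazarin (5,8-dihydroxy-1,4-naphthoquinone)
Product: 2 2,3-dihydronaphthazarin (5,8-dihydroxy-2,3-dihydronaphthalene-1,4-dione)
Conditions: SnCl2·2H2O, 4 M aq. HCl, reflux, Ar
Reagents that add atoms: none
Why: Sn(II) reduction of the quinone to the hydroquinone level, after which the leuco compound should settle as the 2,3-dihydro diketo tautomer held by two peri O–H···O=C hydrogen bonds (quinone reduction with keto–enol tautomerism).

Step 2
Reactants: 2 2,3-dihydronaphthazarin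
Product: 3 1,8:4,5-bis(di-tert-butylsilanediyldioxy)naphthalene (naphthalene-1,4,5,8-tetrol with O1/O8 and O4/O5 each bridged by one tBu2Si unit)
Conditions: tBu2Si(OTf)2 (2.2 equiv), Et3N (6 equiv), CH2Cl2, 0 °C → rt, Ar
Reagents that add atoms: di-tert-butylsilyl bis(trifluoromethanesulfonate), CC(C)(C)[Si](OS(=O)(=O)C(F)(F)F)(OS(=O)(=O)C(F)(F)F)C(C)(C)C
Why: Silylene protection, in which O-silylation of each phenol and intramolecular O-silylation of the peri carbonyl with loss of an α-proton (silyl enol ether formation, here an aromatisation) should close two six-membered dioxasiline rings, peri bridging being the only geometrically possible mode.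

Step 3
Reactants: 3 1,8:4,5-bis(di-tert-butylsilanediyldioxy)naphthalene
Product: 4 2-bromo-1,8:4,5-bis(di-tert-butylsilanediyldioxy)naphthalene
Conditions: NBS (1.0 equiv), CH2Cl2, −20 → 0 °C, dark
Reagents that add atoms: N-bromosuccinimide, O=C1CCC(=O)N1Br
Why: Electrophilic aromatic bromination of a tetra-oxygenated naphthalene whose four free positions are equivalent by symmetry, so one equivalent of NBS should give a single monobromide.

Step 4
Reactants: 4 2-bromo-1,8:4,5-bis(di-tert-butylsilanediyldioxy)naphthalene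
Product: 5 2-(4,4,5,5-tetramethyl-1,3,2-dioxaborolan-2-yl)-1,8:4,5-bis(di-tert-butylsilanediyldioxy)naphthalene
Conditions: B2pin2 (1.3 equiv), PdCl2(dppf) (5 mol %), KOAc (3 equiv), 1,4-dioxane, 85 °C
Reagents that add atoms: bis(pinacolato)diboron, CC1(C)OB(OC1(C)C)B1OC(C)(C)C(C)(C)O1
Why: Miyaura borylation of an aryl bromide under weakly basic, non-nucleophilic conditions that the Si–O(aryl) bonds should tolerate.

Step 5
Reactants: 6 4-methylpent-3-en-1-ol
Product: 7 4-methylpent-3-en-1-yl N,N-diisopropylcarbamate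
Conditions: iPr2NC(O)Cl (1.2 equiv), Et3N (1.5 equiv), CH2Cl2, reflux
Reagents that add atoms: N,N-diisopropylcarbamoyl chloride, CC(C)N(C(C)C)C(Cl)=O
Why: Carbamoylation of a primary alcohol (nucleophilic acyl substitution), which installs the group that directs the lithiation and later serves as the leaving group.

Step 6
Reactants: 7 4-methylpent-3-en-1-yl N,N-diisopropylcarbamate; 5 2-(pinacolboryl)-1,8:4,5-bis(di-tert-butylsilanediyldioxy)naphthalene
Product: 11 (R)-1-[1,8:4,5-bis(di-tert-butylsilanediyldioxy)naphthalen-2-yl]-4-methylpent-3-en-1-ol, via lithiated carbamate 8 (not isolated), via boronate complex 9 (not isolated), via boronic ester 10 (not isolated)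
Conditions: 7 (1.3 equiv), (−)-sparteine (1.3 equiv), s-BuLi (1.25 equiv), Et2O, −78 °C, 5 h; 5 (1.0 equiv), −78 °C, 1 h, then 35 °C, 16 h; NaBO3·4H2O, THF/H2O, rt
Reagents that add atoms: sodium perborate tetrahydrate (supplies the hydroxyl oxygen), [Na+].[Na+].O[B-]1(O)OO[B-](O)(O)OO1
Why: s-BuLi/(−)-sparteine removes the pro-S hydrogen of the O–CH2 group of 7 to give the configurationally stable (S)-α-lithio carbamate 8, which adds to boron of 5 with retention to give boronate complex 9; on warming, naphthalene C2 migrates from boron to C1′ anti to the departing carbamate (inversion at C1′), which forms the C2–C1′ bond and (R)-10, and perborate then replaces boron by OH with retention to give (R)-11. The closest known reaction type is the lithiation–borylation (Matteson-type 1,2-metallate rearrangement) of sparteine-derived lithiated primary O-alkyl carbamates with aryl pinacol boronates, followed by C–B oxidation. No ring is closed. The single new stereocentre C1′ is set by reagent control in the deprotonation that distinguishes the two enantiotopic hydrogens, and is carried through three stereospecific events (retention, inversion, retention). The step needs lithiation at O–CH2 and not at the allylic CH2, which the pre-coordinating carbamate carbonyl secures, and it needs complete, irreversible boronate formation next to an oxygenated position, which the silylene rings secure by holding the O1 substituent away from C2 while the electron-rich aryl group migrates readily. Because 5 carries one C–B bond and the carbenoid one leaving group, only one C–C bond can form.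

Step 7
Reactants: 11 (R)-1-[1,8:4,5-bis(di-tert-butylsilanediyldioxy)naphthalen-2-yl]-4-methylpent-3-en-1-ol
Product: 13 (R)-shikonin, via leucoshikonin 12 (not isolated)
Conditions: TBAF (4.4 equiv), THF, O2 (1 atm), −20 → 0 °C; then AcOH, pH 4 buffer
Reagents that add atoms: none
Why: Fluoride-induced desilylation should release the leuco tetraphenoxide 12, whose autoxidation by O2 (hydroquinone to quinone) at low temperature is expected to be faster than loss of the C1′ oxygen, and C1′ is not involved in either event.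

Step 8
Reactants: 13 (R)-shikonin; 14 3-hydroxy-3-methylbutanoic acid
Product: 15 β-HIVS, (R)-1-(5,8-dihydroxy-1,4-dioxo-1,4-dihydronaphthalen-2-yl)-4-methylpent-3-en-1-yl 3-hydroxy-3-methylbutanoate
Conditions: 14 (1.5 equiv), DCC (1.6 equiv), DMAP (0.2 equiv), CH2Cl2, 0 °C → rt
Reagents that add atoms: none
Why: Steglich esterification, in which the peri-hydrogen-bonded phenols and the hindered tertiary OH of 14 should stay unreactive so that only the secondary side-chain OH is acylated, with the configuration at C1′ unchanged because only the O–H bond reacts.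

**Compound list**

1 | naphthazarin (5,8-dihydroxy-1,4-naphthoquinone) | O=C1C=CC(=O)c2c(O)ccc(O)c12 | starting material
2 | 2,3-dihydronaphthazarin (5,8-dihydroxy-2,3-dihydronaphthalene-1,4-dione) | O=C1CCC(=O)c2c(O)ccc(O)c12 | intermediate
3 | 1,8:4,5-bis(di-tert-butylsilanediyldioxy)naphthalene | c1cc2O[Si](C(C)(C)C)(C(C)(C)C)Oc3ccc4O[Si](C(C)(C)C)(C(C)(C)C)Oc1c4c32 | intermediate
4 | 2-bromo-1,8:4,5-bis(di-tert-butylsilanediyldioxy)naphthalene | Brc1cc2O[Si](C(C)(C)C)(C(C)(C)C)Oc3ccc4O[Si](C(C)(C)C)(C(C)(C)C)Oc1c4c32 | intermediate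
5 | 2-(4,4,5,5-tetramethyl-1,3,2-dioxaborolan-2-yl)-1,8:4,5-bis(di-tert-butylsilanediyldioxy)naphthalene | CC1(C)OB(OC1(C)C)c1cc2O[Si](C(C)(C)C)(C(C)(C)C)Oc3ccc4O[Si](C(C)(C)C)(C(C)(C)C)Oc1c4c32 | intermediate
6 | 4-methylpent-3-en-1-ol | CC(C)=CCCO | starting material
7 | 4-methylpent-3-en-1-yl N,N-diisopropylcarbamate | CC(C)=CCCOC(=O)N(C(C)C)C(C)C | intermediate
8 | (S)-1-lithio-4-methylpent-3-en-1-yl N,N-diisopropylcarbamate (as its sparteine complex) | CC(C)=CC[C@@H](OC(=O)N(C(C)C)C(C)C)[Li] | intermediate (not isolated)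
9 | lithium boronate complex of 5 with the (S)-1-(diisopropylcarbamoyloxy)-4-methylpent-3-en-1-yl group on boron | [Li+].CC(C)=CC[C@@H](OC(=O)N(C(C)C)C(C)C)[B-]1(OC(C)(C)C(C)(C)O1)c1cc2O[Si](C(C)(C)C)(C(C)(C)C)Oc3ccc4O[Si](C(C)(C)C)(C(C)(C)C)Oc1c4c32 | intermediate (not isolated)
10 | (R)-2-[4-methyl-1-(pinacolboryl)pent-3-en-1-yl]-1,8:4,5-bis(di-tert-butylsilanediyldioxy)naphthalene | CC(C)=CC[C@@H](B1OC(C)(C)C(C)(C)O1)c1cc2O[Si](C(C)(C)C)(C(C)(C)C)Oc3ccc4O[Si](C(C)(C)C)(C(C)(C)C)Oc1c4c32 | intermediate (not isolated)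
11 | (R)-1-[1,8:4,5-bis(di-tert-butylsilanediyldioxy)naphthalen-2-yl]-4-methylpent-3-en-1-ol | CC(C)=CC[C@@H](O)c1cc2O[Si](C(C)(C)C)(C(C)(C)C)Oc3ccc4O[Si](C(C)(C)C)(C(C)(C)C)Oc1c4c32 | intermediate
12 | leucoshikonin, (R)-2-(1-hydroxy-4-methylpent-3-en-1-yl)naphthalene-1,4,5,8-tetrol (formed as its phenoxide) | CC(C)=CC[C@@H](O)c1cc(O)c2c(O)ccc(O)c2c1O | intermediate (not isolated)
13 | (R)-shikonin, 5,8-dihydroxy-2-[(1R)-1-hydroxy-4-methylpent-3-en-1-yl]naphthalene-1,4-dione | CC(C)=CC[C@@H](O)C1=CC(=O)c2c(O)ccc(O)c2C1=O | intermediate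
14 | 3-hydroxy-3-methylbutanoic acid | CC(C)(O)CC(=O)O | starting material
15 | β-HIVS, (R)-1-(5,8-dihydroxy-1,4-dioxo-1,4-dihydronaphthalen-2-yl)-4-methylpent-3-en-1-yl 3-hydroxy-3-methylbutanoate | CC(C)=CC[C@@H](OC(=O)CC(C)(C)O)C1=CC(=O)c2c(O)ccc(O)c2C1=O | target

Total step count: 8. Longest linear sequence: 7 steps (1, 2, 3, 4, 6, 7, 8).

**Steps most likely to fail**

Step 6. The boronate complex may form incompletely or reversibly next to the oxygenated ring position, which would erode the enantiomeric purity; allylic deprotonation of 7 may compete; and the silylene rings may partly open during the oxidative work-up. The fallback sets the stereocentre by reduction and not during C–C bond formation. It sets out from bromide 4: bromine–lithium exchange (t-BuLi, THF, −78 °C) would give 2-lithio-1,8:4,5-bis(di-tert-butylsilanediyldioxy)naphthalene F2. This would be acylated with N-methoxy-N-methyl-4-methylpent-3-enamide F1 (made from commercial 4-methylpent-3-enoic acid with carbonyldiimidazole and N,O-dimethylhydroxylamine hydrochloride) to give 1-[1,8:4,5-bis(di-tert-butylsilanediyldioxy)naphthalen-2-yl]-4-methylpent-3-en-1-one F3. Enantioselective reduction of this aryl alkyl ketone with (+)-B-chlorodiisopinocampheylborane (THF, −25 °C; the enantiomer expected to give the R alcohol when the aryl group is the larger substituent) would return to the route at compound 11.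

Step 7. The C1′ oxygen may be lost at the leuco stage (elimination through an ortho-quinone methide, a Marschalk-type deoxygenation), or the naphthazarin anion may decompose under base and peroxide before the quench. The fallback avoids any hydroquinone-level intermediate. It sets out from compound 11: Steglich esterification with 14 (DCC, DMAP, CH2Cl2) would give (R)-1-[1,8:4,5-bis(di-tert-butylsilanediyldioxy)naphthalen-2-yl]-4-methylpent-3-en-1-yl 3-hydroxy-3-methylbutanoate F4. Oxidative desilylation with ceric ammonium nitrate (MeCN/H2O, 0 °C) should then give the quinone directly, as (R)-1-{5,8-bis[di-tert-butyl(hydroxy)silyloxy]-1,4-dioxo-1,4-dihydronaphthalen-2-yl}-4-methylpent-3-en-1-yl 3-hydroxy-3-methylbutanoate F5 and its ring isomer (R)-1-{1,4-bis[di-tert-butyl(hydroxy)silyloxy]-5,8-dioxo-5,8-dihydronaphthalen-2-yl}-4-methylpent-3-en-1-yl 3-hydroxy-3-methylbutanoate F6. Both are expected to converge on one naphthazarin with HF·pyridine (THF, 0 °C), so the fallback comes back to the route at compound 15.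

Step 8. The activated β-hydroxy acid may self-condense, close to a β-lactone or dehydrate, and a phenolic OH may be acylated in competition. The fallback masks the tertiary OH. It sets out from compounds 13 and 14: 14 would be silylated (TESCl, imidazole, DMF) to triethylsilyl 3-methyl-3-(triethylsilyloxy)butanoate F7, and the silyl ester alone hydrolysed (K2CO3, MeOH/H2O, 0 °C) to 3-methyl-3-(triethylsilyloxy)butanoic acid F8. Coupling of F8 with 13 (DCC, DMAP, CH2Cl2) would give (R)-1-(5,8-dihydroxy-1,4-dioxo-1,4-dihydronaphthalen-2-yl)-4-methylpent-3-en-1-yl 3-methyl-3-(triethylsilyloxy)butanoate F9, and HF·pyridine (THF, 0 °C) would return to the route at compound 15.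

**Further compounds**

F1 | step 6 | N-methoxy-N-methyl-4-methylpent-3-enamide | CC(C)=CCC(=O)N(C)OC
F2 | step 6 | 2-lithio-1,8:4,5-bis(di-tert-butylsilanediyldioxy)naphthalene | [Li]c1cc2O[Si](C(C)(C)C)(C(C)(C)C)Oc3ccc4O[Si](C(C)(C)C)(C(C)(C)C)Oc1c4c32
F3 | step 6 | 1-[1,8:4,5-bis(di-tert-butylsilanediyldioxy)naphthalen-2-yl]-4-methylpent-3-en-1-one | CC(C)=CCC(=O)c1cc2O[Si](C(C)(C)C)(C(C)(C)C)Oc3ccc4O[Si](C(C)(C)C)(C(C)(C)C)Oc1c4c32
F4 | step 7 | (R)-1-[1,8:4,5-bis(di-tert-butylsilanediyldioxy)naphthalen-2-yl]-4-methylpent-3-en-1-yl 3-hydroxy-3-methylbutanoate | CC(C)=CC[C@@H](OC(=O)CC(C)(C)O)c1cc2O[Si](C(C)(C)C)(C(C)(C)C)Oc3ccc4O[Si](C(C)(C)C)(C(C)(C)C)Oc1c4c32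
F5 | step 7 | (R)-1-{5,8-bis[di-tert-butyl(hydroxy)silyloxy]-1,4-dioxo-1,4-dihydronaphthalen-2-yl}-4-methylpent-3-en-1-yl 3-hydroxy-3-methylbutanoate | CC(C)=CC[C@@H](OC(=O)CC(C)(C)O)C1=CC(=O)c2c(O[Si](O)(C(C)(C)C)C(C)(C)C)ccc(O[Si](O)(C(C)(C)C)C(C)(C)C)c2C1=O
F6 | step 7 | (R)-1-{1,4-bis[di-tert-butyl(hydroxy)silyloxy]-5,8-dioxo-5,8-dihydronaphthalen-2-yl}-4-methylpent-3-en-1-yl 3-hydroxy-3-methylbutanoate | CC(C)=CC[C@@H](OC(=O)CC(C)(C)O)c1cc(O[Si](O)(C(C)(C)C)C(C)(C)C)c2C(=O)C=CC(=O)c2c1O[Si](O)(C(C)(C)C)C(C)(C)C
F7 | step 8 | triethylsilyl 3-methyl-3-(triethylsilyloxy)butanoate | CC[Si](CC)(CC)OC(=O)CC(C)(C)O[Si](CC)(CC)CC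
F8 | step 8 | 3-methyl-3-(triethylsilyloxy)butanoic acid | CC[Si](CC)(CC)OC(C)(C)CC(=O)O
F9 | step 8 | (R)-1-(5,8-dihydroxy-1,4-dioxo-1,4-dihydronaphthalen-2-yl)-4-methylpent-3-en-1-yl 3-methyl-3-(triethylsilyloxy)butanoate | CC(C)=CC[C@@H](OC(=O)CC(C)(C)O[Si](CC)(CC)CC)C1=CC(=O)c2c(O)ccc(O)c2C1=O
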